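The ten-membered carbocycle is cut at C1–C2. There an unfunctionalised CH2 (C2) meets the sp2 carbon C1 of the ring-cis C1=C10 alkene, well away from the C6–C9 stereocentres. In one operation the C2=C3 end of a C2–C5 diene is hydroborated and the alkylborane is cross-coupled to a (Z)-C1 alkenyl iodide. This closes the ring with both ring alkene geometries set beforehand. Seco precursor 21 already holds the trans C6/C7 γ-lactone, all four stereocentres and three differentiated ethers (O8 MOM, O9 TES, O14 TBS). Its C11=C13 methylene is stored as a propanethiol adduct, so borane, palladium and base find one reactive alkene and one C–I bond.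

Key step: step 12

Remark on numbering: germacrane numbering (C1–C15) is used for every fragment. C11 in 19–24 is an inconsequential epimer mixture, left undefined in the SMILES and erased in step 13.

Remark on design:
- A free α-methylene lactone would offer 9-BBN, the alkenylpalladium species and aqueous carbonate a second reactive alkene. It is therefore masked from step 10 to step 13.
- Open-chain bromomethacrylate Barbier reactions favour cis-lactones. The trans-lactone is instead reached through a ring-locked bromolactone followed by acyl migration.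
- The syn C8/C9 diol comes from one reagent-controlled alkoxyallylboration.

Step 1
Reactants: 1 allyl methoxymethyl ether; 2 (+)-B-methoxydiisopinocampheylborane; 3 3-(trimethylsilyl)prop-2-ynal
Product: 6 (3S,4S)-3-(methoxymethoxy)hex-1-en-5-yn-4-ol, via alkoxyallylborane 4 (not isolated), via silylated enynol 5 (not isolated)
Conditions: s-BuLi, THF, −78 °C; 2; BF3·OEt2; 3, −78 °C; then 3 M NaOH, 30% H2O2, 0 °C to rt; MeOH, rt
Reagents that add atoms: none
Why: Brown alkoxyallylboration through a Zimmerman–Traxler chair, in which the Z-alkoxyallyl geometry gives the syn C8/C9 relationship and the isopinocampheyl groups from (−)-α-pinene direct attack to the Re face of the ynal (9S, hence 8S), while the alkaline work-up in methanol also removes the alkynyl silyl group.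

Step 2
Reactants: 6 (3S,4S)-3-(methoxymethoxy)hex-1-en-5-yn-4-ol
Product: 8 (3S,4S,5E)-6-iodo-5-{[isopropoxy(dimethyl)silyl]methyl}-3-(methoxymethoxy)hexa-1,5-dien-4-ol, via magnesium chelate 7 (not isolated)
Conditions: (i-PrO)Me2SiCH2MgCl (4 equiv), CuI (0.2 equiv), THF, −20 °C to rt; then I2, −40 to 0 °C
Reagents that add atoms: (isopropoxydimethylsilyl)methylmagnesium chloride, CC(C)O[Si](C)(C)C[Mg]Cl; iodine, II
Why: Copper-catalysed hydroxyl-directed anti-carbomagnesiation of a propargylic alcohol, in which the magnesium alkoxide delivers the silylmethyl group (C14) to C10 and holds magnesium on C1 in a five-membered chelate cis to C9, so that iodinolysis with retention fixes the later ring-cis geometry without touching a stereocentre.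

Step 3
Reactants: 8 iodo allylsilane
Product: 9 (2Z,3S,4S)-2-(iodomethylidene)-4-(methoxymethoxy)hex-5-ene-1,3-diol
Conditions: 30% H2O2, KF, KHCO3, THF/MeOH, rt
Reagents that add atoms: hydrogen peroxide, OO
Why: Tamao oxidation, in which peroxide attacks the fluoride-activated alkoxysilane and the C14–Si bond migrates to oxygen without allylic transposition, leaving the alkenyl iodide, vinyl group and MOM ether untouched.

Step 4
Reactants: 9 diol
Product: 10 (3S,4S,5Z)-5-{[(tert-butyldimethylsilyl)oxy]methyl}-6-iodo-3-(methoxymethoxy)hexa-1,5-dien-4-ol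
Conditions: TBSCl, imidazole, CH2Cl2, −10 °C
Reagents that add atoms: tert-butyldimethylsilyl chloride, CC(C)(C)[Si](C)(C)Cl
Why: Sterically controlled silylation, since the primary allylic O14 hydroxyl reacts much faster than the flanked secondary C9 hydroxyl, which stays free for acylation.

Step 5
Reactants: 10 C9 alcohol; 11 2-(bromomethyl)acrylic acid
Product: 12 (3S,4S,5Z)-5-{[(tert-butyldimethylsilyl)oxy]methyl}-6-iodo-3-(methoxymethoxy)hexa-1,5-dien-4-yl 2-(bromomethyl)acrylate
Conditions: DCC, DMAP (cat.), CH2Cl2, 0 °C
Reagents that add atoms: none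
Why: Steglich esterification places C11–C13 on O9 with retention at C9, and carbodiimide activation keeps nucleophilic amine to a catalytic amount so that the allylic bromide is not quaternised.

Step 6
Reactants: 12 bromomethacrylate
Product: 13 (5S,6S)-3-(bromomethyl)-6-[(1Z)-3-{(tert-butyldimethylsilyl)oxy}-1-iodoprop-1-en-2-yl]-5-(methoxymethoxy)-5,6-dihydro-2H-pyran-2-one
Conditions: second-generation Hoveyda–Grubbs catalyst (5–10 mol%), toluene (5 mM), 80 °C, argon sparge
Reagents that add atoms: none
Why: Ring-closing metathesis starts at the monosubstituted C7 vinyl group and closes onto the 1,1-disubstituted acrylate to a six-membered enoate with loss of ethene, the trisubstituted alkenyl iodide being inert to the ruthenium carbene, and the new ring forces C8 cis to the C12 carbonyl.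

Step 7
Reactants: 14 (E)-3-methylpent-2-en-4-yn-1-ol
Product: 15 (E)-3-methylpenta-2,4-dien-1-ol
Conditions: H2 (1 atm), Pd/CaCO3 poisoned with Pb(OAc)2 (Lindlar catalyst), quinoline, Et2O/pentane, 0 °C
Reagents that add atoms: none
Why: Lindlar semihydrogenation of a terminal alkyne stops at the alkene in the presence of quinoline and leaves the E-trisubstituted C4=C5 bond unchanged.

Step 8
Reactants: 15 dienol
Product: 16 (E)-3-methylpenta-2,4-dienal
Conditions: MnO2, CH2Cl2, rt; used directly as a solution
Reagents that add atoms: none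
Why: MnO2 oxidises allylic alcohols under neutral conditions, so the E geometry and the diene are kept.

Step 9
Reactants: 13 bromolactone; 16 dienal
Product: 18 α-methylene-δ-lactone (O9–C12) bearing at C7 the (R)-1-hydroxy-(2E)-3-methylpenta-2,4-dienyl group, (6R,7S,8S,9S), via allylindium bromide 17 (not isolated)
Conditions: indium powder, THF/H2O (3:1), rt
Reagents that add atoms: none
Why: Indium Barbier 2-(alkoxycarbonyl)allylation, in which the allylmetal reacts at its γ-carbon C7 through a chair transition state where the ring locks C8 trans to C13 (E-crotyl type, giving the C6/C7 relationship of a trans-lactone) and the aldehyde approaches the ring face opposite the cis-disposed C8 OMOM and C9 alkenyl groups (setting C7), with 1,2-addition to the enal as is usual for allylindiums.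

Step 10
Reactants: 18 δ-lactone alcohol
Product: 20 seco trans-γ-lactone (O6–C12) with free C9 hydroxyl and C13 propylthio mask, via thiol adduct 19 (not isolated)
Conditions: n-PrSH, Et3N (cat.), CH2Cl2, 0 °C; then DBU, rt
Reagents that add atoms: propane-1-thiol, CCCS
Why: Base-catalysed thia-Michael addition masks C11=C13 and DBU-mediated translactonisation then moves the acyl group from O9 to O6, because the five-membered trans-lactone is the thermodynamic sink (the δ-lactone must keep one of its three ring substituents axial), no bond to C6–C9 being broken.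

Step 11
Reactants: 20 C9 alcohol
Product: 21 key precursor, (Z)-C1 alkenyl iodide with C2–C5 diene, trans-γ-lactone, O8 MOM, O9 TES, O14 TBS and C13 propylthio mask
Conditions: TESOTf, 2,6-lutidine, CH2Cl2, −78 °C
Reagents that add atoms: triethylsilyl trifluoromethanesulfonate, CC[Si](CC)(CC)OS(=O)(=O)C(F)(F)F
Why: A silyl triflate with a hindered pyridine silylates the crowded allylic C9 hydroxyl at low temperature without disturbing lactone, thioether or diene, and an ether is used instead of the final acetate because an allylic ester would ionise on zerovalent palladium.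

Step 12
Reactants: 21 key precursor
Product: 23 ten-membered macrocycle with trans-γ-lactone, ring-cis C1=C10, ring-trans C4=C5, O8 MOM, O9 TES, O14 TBS and C13 propylthio mask, via alkylborane 22 (not isolated)
Conditions: 9-BBN dimer, THF, 0 °C to rt; H2O; then slow syringe-pump addition to PdCl2(dppf) (20 mol%), AsPh3 (40 mol%), Cs2CO3, DMF/THF/H2O, 50 °C, final concentration 1 mM
Reagents that add atoms: none
Why: 9-BBN adds to the only monosubstituted alkene of 21, the C2=C3 end of the diene, placing boron on C2 because the bulky bicyclic borane avoids the substituted carbon and ignores the trisubstituted C4=C5 and C1=C10 bonds, and with C11=C13 stored as a thioether no electron-poor alkene remains to be reduced, carbopalladated or attacked by base. Zerovalent palladium formed from PdCl2(dppf) inserts into the C1–I bond with retention, the hydroxyborate of 22 hands C2 to divalent palladium, and reductive elimination makes C1–C2. This is an intramolecular B-alkyl Suzuki–Miyaura coupling, a reaction type already used to close medium and large carbocycles. The ten-membered ring closes end to end by C(sp3)–C(sp2) reductive elimination from an eleven-membered palladacycle, not by addition to a π bond. No stereocentre is created and both ring alkenes are inherited, ring-cis C1=C10 from the Z-iodide and ring-trans C4=C5 from 16. The required preference for ring closure over dimerisation, β-hydride elimination and protodeboronation is served by pseudo-high dilution, by the wide-bite-angle dppf ligand with AsPh3, and by the turn imposed by the trans-lactone and by the iodide lying cis to C9.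

Step 13
Reactants: 23 masked macrocycle
Product: 25 macrocyclic α-methylene-γ-lactone with O8 MOM, O9 TES and O14 TBS, via sulfonium iodide 24 (not isolated)
Conditions: MeI, MeCN, 35 °C; then sat. aq NaHCO3, rt
Reagents that add atoms: none
Why: S-Methylation turns the thioether into a sulfonium leaving group and mild base then triggers E1cB elimination across C11–C13, the classical release of a thiol-protected α-methylene lactone, which also erases the C11 stereocentre.

Step 14
Reactants: 25 MOM ether
Product: 27 macrocyclic C8 alcohol with O9 TES and O14 TBS, via bipyridinium salt 26 (not isolated)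
Conditions: TMSOTf, 2,2'-bipyridyl, CH2Cl2, 0 °C; then H2O, rt
Reagents that add atoms: none
Why: The silyl triflate–bipyridyl pair converts the MOM acetal into a water-labile pyridinium-type salt under non-acidic conditions, so both silyl ethers, the lactone and the acid-sensitive cyclodecadiene are spared and C8 keeps its C–O bond.

Step 15
Reactants: 11 2-(bromomethyl)acrylic acid; 28 4-methoxybenzyl alcohol
Product: 29 2-{[(4-methoxybenzyl)oxy]methyl}acrylic acid
Conditions: NaH (2.2 equiv), THF, 0 °C to rt; then 1 M HCl
Reagents that add atoms: none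
Why: Williamson-type displacement of the allylic bromide of the carboxylate salt by the benzylic alkoxide, in which direct and allylically shifted attack give the same product.

Step 16
Reactants: 27 C8 alcohol; 29 protected side-chain acid
Product: 31 C8 ester with PMB-protected side chain, O9 TES and O14 TBS, via mixed anhydride 30 (not isolated)
Conditions: 2,4,6-Cl3C6H2COCl, Et3N, toluene, rt; then 27, DMAP, rt
Reagents that add atoms: none
Why: Yamaguchi esterification, in which DMAP attacks the mixed anhydride at the less hindered acryloyl carbonyl and the acylpyridinium acylates the only free hydroxyl, the hindered C8–OH, with retention, while O9 is still silylated so that no acyl migration can compete.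

Step 17
Reactants: 31 bis-silyl ether
Product: 32 C9,C14 diol with PMB-protected C8 ester
Conditions: HF·pyridine, pyridine, THF, 0 °C to rt
Reagents that add atoms: none
Why: Buffered fluoride cleaves the secondary triethylsilyl and the primary allylic tert-butyldimethylsilyl ethers together, while the esters, the PMB ether and both Michael acceptors are inert.

Step 18
Reactants: 32 diol
Product: 33 C14 enal with free C9 hydroxyl
Conditions: TEMPO (cat.), PhI(OAc)2, CH2Cl2, rt
Reagents that add atoms: none
Why: Oxoammonium (TEMPO) oxidation strongly prefers primary alcohols, so C14 becomes the enal and the C9 carbinol remains, the C1=C10 geometry already being the favoured one for a β-alkyl enal.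

Step 19
Reactants: 33 C9 alcohol
Product: 34 C9 acetate with PMB-protected side chain
Conditions: Ac2O, pyridine, DMAP (cat.), CH2Cl2, 0 °C
Reagents that add atoms: acetic anhydride, CC(=O)OC(C)=O
Why: DMAP-catalysed acetylation of the one remaining hydroxyl, run cold and briefly to forestall O8-to-O9 acyl migration.

Step 20
Reactants: 34 PMB ether
Product: 35 target CNP0177123.1
Conditions: DDQ, CH2Cl2/pH 7 phosphate buffer, 0 °C
Reagents that add atoms: none
Why: Oxidative PMB cleavage by hydride abstraction at the electron-rich benzylic position under buffered neutral conditions, which leave the enal, the three esters and the two α-methylene carbonyl units intact.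

Compound list

1 | allyl methoxymethyl ether | C=CCOCOC | starting material
2 | (+)-B-methoxydiisopinocampheylborane (from (−)-α-pinene) | COB([C@H]1C[C@H]2C[C@@H]([C@@H]1C)C2(C)C)[C@H]1C[C@H]2C[C@@H]([C@@H]1C)C2(C)C | starting material
3 | 3-(trimethylsilyl)prop-2-ynal | C[Si](C)(C)C#CC=O | starting material
4 | [(Z)-3-(methoxymethoxy)allyl]diisopinocampheylborane | COCO/C=C\CB([C@H]1C[C@H]2C[C@@H]([C@@H]1C)C2(C)C)[C@H]1C[C@H]2C[C@@H]([C@@H]1C)C2(C)C | intermediate
5 | (3S,4S)-3-(methoxymethoxy)-6-(trimethylsilyl)hex-1-en-5-yn-4-ol | C[Si](C)(C)C#C[C@H](O)[C@@H](OCOC)C=C | intermediate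
6 | (3S,4S)-3-(methoxymethoxy)hex-1-en-5-yn-4-ol | C#C[C@H](O)[C@@H](OCOC)C=C | intermediate
7 | five-membered alkenylmagnesium alkoxide chelate (O9–Mg–C1) | [Mg]1C=C(C[Si](C)(C)OC(C)C)[C@H](O1)[C@@H](OCOC)C=C | intermediate
8 | (3S,4S,5E)-6-iodo-5-{[isopropoxy(dimethyl)silyl]methyl}-3-(methoxymethoxy)hexa-1,5-dien-4-ol | I/C=C(/C[Si](C)(C)OC(C)C)[C@H](O)[C@@H](OCOC)C=C | intermediate
9 | (2Z,3S,4S)-2-(iodomethylidene)-4-(methoxymethoxy)hex-5-ene-1,3-diol | I/C=C(/CO)[C@H](O)[C@@H](OCOC)C=C | intermediate
10 | (3S,4S,5Z)-5-{[(tert-butyldimethylsilyl)oxy]methyl}-6-iodo-3-(methoxymethoxy)hexa-1,5-dien-4-ol | I/C=C(/CO[Si](C)(C)C(C)(C)C)[C@H](O)[C@@H](OCOC)C=C | intermediate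
11 | 2-(bromomethyl)acrylic acid | C=C(CBr)C(=O)O | starting material
12 | O9 2-(bromomethyl)acrylate of 10 | I/C=C(/CO[Si](C)(C)C(C)(C)C)[C@H](OC(=O)C(=C)CBr)[C@@H](OCOC)C=C | intermediate
13 | (5S,6S)-3-(bromomethyl)-6-[(1Z)-3-{(tert-butyldimethylsilyl)oxy}-1-iodoprop-1-en-2-yl]-5-(methoxymethoxy)-5,6-dihydro-2H-pyran-2-one | I/C=C(/CO[Si](C)(C)C(C)(C)C)[C@@H]1OC(=O)C(CBr)=C[C@@H]1OCOC | intermediate
14 | (E)-3-methylpent-2-en-4-yn-1-ol | C#C/C(C)=C/CO | starting material
15 | (E)-3-methylpenta-2,4-dien-1-ol | C=C/C(C)=C/CO | intermediate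
16 | (E)-3-methylpenta-2,4-dienal | C=C/C(C)=C/C=O | intermediate
17 | allylindium dibromide from 13 (drawn as the simplest of the allylindium bromides present) | I/C=C(/CO[Si](C)(C)C(C)(C)C)[C@@H]1OC(=O)C(C[In](Br)Br)=C[C@@H]1OCOC | intermediate
18 | α-methylene-δ-lactone (O9–C12) with C7 (R)-1-hydroxy-(2E)-3-methylpenta-2,4-dienyl group trans to the cis C8-OMOM/C9-alkenyl pair, (6R,7S,8S,9S) | I/C=C(/CO[Si](C)(C)C(C)(C)C)[C@@H]1OC(=O)C(=C)[C@@H]([C@H](O)/C=C(\C)C=C)[C@@H]1OCOC | intermediate
19 | propanethiol adduct of 18 (δ-lactone, C11 epimers) | I/C=C(/CO[Si](C)(C)C(C)(C)C)[C@@H]1OC(=O)C(CSCCC)[C@@H]([C@H](O)/C=C(\C)C=C)[C@@H]1OCOC | intermediate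
20 | seco trans-γ-lactone (O6–C12), free C9–OH, O8 MOM, O14 TBS, C13 propylthio; C6–C9 as in 35 | I/C=C(/CO[Si](C)(C)C(C)(C)C)[C@H](O)[C@@H](OCOC)[C@H]1C(CSCCC)C(=O)O[C@@H]1/C=C(\C)C=C | intermediate
21 | key precursor, O9 triethylsilyl ether of 20 | I/C=C(/CO[Si](C)(C)C(C)(C)C)[C@H](O[Si](CC)(CC)CC)[C@@H](OCOC)[C@H]1C(CSCCC)C(=O)O[C@@H]1/C=C(\C)C=C | intermediate
22 | C2 B-alkyl-9-borabicyclo[3.3.1]nonane from 21 | I/C=C(/CO[Si](C)(C)C(C)(C)C)[C@H](O[Si](CC)(CC)CC)[C@@H](OCOC)[C@H]1C(CSCCC)C(=O)O[C@@H]1/C=C(\C)CCB1C2CCCC1CCC2 | intermediate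
23 | ten-membered macrocycle, trans-γ-lactone, ring-cis C1=C10, ring-trans C4=C5, O8 MOM, O9 TES, O14 TBS, C13 propylthio | COCO[C@H]1[C@H]2C(CSCCC)C(=O)O[C@@H]2/C=C(\C)CC/C=C(/CO[Si](C)(C)C(C)(C)C)[C@@H]1O[Si](CC)(CC)CC | intermediate
24 | S-methyl sulfonium iodide of 23 | COCO[C@H]1[C@H]2C(C[S+](C)CCC)C(=O)O[C@@H]2/C=C(\C)CC/C=C(/CO[Si](C)(C)C(C)(C)C)[C@@H]1O[Si](CC)(CC)CC.[I-] | intermediate
25 | macrocyclic α-methylene-γ-lactone, O8 MOM, O9 TES, O14 TBS | COCO[C@H]1[C@H]2C(=C)C(=O)O[C@@H]2/C=C(\C)CC/C=C(/CO[Si](C)(C)C(C)(C)C)[C@@H]1O[Si](CC)(CC)CC | intermediate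
26 | O8-CH2-(2,2'-bipyridin-1-ium) triflate from 25 | c1ccc(nc1)-c1cccc[n+]1CO[C@H]1[C@H]2C(=C)C(=O)O[C@@H]2/C=C(\C)CC/C=C(/CO[Si](C)(C)C(C)(C)C)[C@@H]1O[Si](CC)(CC)CC.[O-]S(=O)(=O)C(F)(F)F | intermediate
27 | macrocyclic C8 alcohol, O9 TES, O14 TBS | O[C@H]1[C@H]2C(=C)C(=O)O[C@@H]2/C=C(\C)CC/C=C(/CO[Si](C)(C)C(C)(C)C)[C@@H]1O[Si](CC)(CC)CC | intermediate
28 | 4-methoxybenzyl alcohol | COc1ccc(CO)cc1 | starting material
29 | 2-{[(4-methoxybenzyl)oxy]methyl}acrylic acid | C=C(COCc1ccc(OC)cc1)C(=O)O | intermediate
30 | mixed anhydride of 29 and 2,4,6-trichlorobenzoic acid | C=C(COCc1ccc(OC)cc1)C(=O)OC(=O)c1c(Cl)cc(Cl)cc1Cl | intermediate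
31 | C8 2-{[(4-methoxybenzyl)oxy]methyl}acrylate, O9 TES, O14 TBS | C=C(COCc1ccc(OC)cc1)C(=O)O[C@H]1[C@H]2C(=C)C(=O)O[C@@H]2/C=C(\C)CC/C=C(/CO[Si](C)(C)C(C)(C)C)[C@@H]1O[Si](CC)(CC)CC | intermediate
32 | C9,C14 diol of 31 | C=C(COCc1ccc(OC)cc1)C(=O)O[C@H]1[C@H]2C(=C)C(=O)O[C@@H]2/C=C(\C)CC/C=C(/CO)[C@@H]1O | intermediate
33 | C14 enal, free C9–OH | C=C(COCc1ccc(OC)cc1)C(=O)O[C@H]1[C@H]2C(=C)C(=O)O[C@@H]2/C=C(\C)CC/C=C(/C=O)[C@@H]1O | intermediate
34 | C9 acetate, PMB-protected side chain | C=C(COCc1ccc(OC)cc1)C(=O)O[C@H]1[C@H]2C(=C)C(=O)O[C@@H]2/C=C(\C)CC/C=C(/C=O)[C@@H]1OC(C)=O | intermediate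
35 | (6R,7S,8S,9S)-9-acetoxy-8-[2-(hydroxymethyl)acryloyloxy]-14-oxogermacra-1(10),4,11(13)-trien-12,6-olide, ring-cis C1=C10, ring-trans C4=C5 (CNP0177123.1) | C=C(CO)C(=O)O[C@H]1[C@H]2C(=C)C(=O)O[C@@H]2/C=C(\C)CC/C=C(/C=O)[C@@H]1OC(C)=O | target

Total step count: 20. Longest linear sequence: 17 (steps 1–6, 9–14, 16–20).

Steps most likely to fail

Step 12. Oligomerisation, β-hydride elimination from the alkylpalladium species or protodeboronation may outrun the strained ring closure. The fallback is an intramolecular Negishi coupling, which needs neither base nor water and uses a faster-transmetalating sp3 organometallic. It sets out from 21 and comes back at 23. Borane 22 is oxidised with Me3NO, which spares the thioether, to the C2 primary alcohol F1. Appel iodination (I2, PPh3, imidazole) gives the C2 primary iodide F2. Zinc dust activated with LiCl inserts into the sp3 C–I bond in preference to the alkenyl C–I bond and gives the alkylzinc iodide F3. This is added slowly to Pd(PPh3)4 in THF to form C1–C2 and deliver 23.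

Step 2. The bulky Grignard reagent may add sluggishly to the hindered secondary alkoxide, mere alkyne deprotonation may prevail, or the allylsilane may be lost during iodinolysis. In the fallback the C10 branching and the alkene geometry are set by syn-silylformylation instead of anti-carbometalation. It sets out from borane 4 (made from 1 and 2) and comes back at 10, replacing steps 1–4. Commercial tert-butyldimethyl(prop-2-ynyloxy)silane, PhMe2SiH and CO with Rh4(CO)12 add silicon to C1 and formyl to C10 in a syn sense. This gives the (Z)-β-silyl enal F4, with silicon cis to the C9 aldehyde. Alkoxyallylboration of F4 with 4 gives the syn alcohol F5. N-Iodosuccinimide in hexafluoroisopropanol then replaces silicon by iodine with retention and gives 10.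

Step 9. In water the allylmetal may be protonated before its hindered γ-carbon C7 reaches the aldehyde. It may also expel the C8 alkoxy group reductively, or react through a less ordered transition state and erode the C6 configuration. The fallback uses an isolable allylboronate and a thermal allylboration. It sets out from 12 and comes back at 18. B2pin2, CuCl and KOAc in DMF exchange the activated allylic bromide by conjugate borylation–elimination, which is degenerate in regiochemistry at this open-chain stage, and give the 2-(borylmethyl)acrylate F6. Ring-closing metathesis as in step 6 gives the ring-locked allylboronate F7. Heating F7 with 16 in toluene, if needed with catalytic Sc(OTf)3, forms C6–C7 through a closed six-membered transition state with the same facial and E-crotyl-type control. Aqueous work-up gives 18.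

Further compounds

F1 | step 12 | C2 primary alcohol from 21 (hydroboration–oxidation) | I/C=C(/CO[Si](C)(C)C(C)(C)C)[C@H](O[Si](CC)(CC)CC)[C@@H](OCOC)[C@H]1C(CSCCC)C(=O)O[C@@H]1/C=C(\C)CCO
F2 | step 12 | C2 primary iodide | I/C=C(/CO[Si](C)(C)C(C)(C)C)[C@H](O[Si](CC)(CC)CC)[C@@H](OCOC)[C@H]1C(CSCCC)C(=O)O[C@@H]1/C=C(\C)CCI
F3 | step 12 | C2 alkylzinc iodide | I/C=C(/CO[Si](C)(C)C(C)(C)C)[C@H](O[Si](CC)(CC)CC)[C@@H](OCOC)[C@H]1C(CSCCC)C(=O)O[C@@H]1/C=C(\C)CC[Zn]I
F4 | step 2 | (Z)-2-{[(tert-butyldimethylsilyl)oxy]methyl}-3-[dimethyl(phenyl)silyl]prop-2-enal | C[Si](C)(c1ccccc1)/C=C(/CO[Si](C)(C)C(C)(C)C)C=O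
F5 | step 2 | (3S,4S,5Z)-5-{[(tert-butyldimethylsilyl)oxy]methyl}-6-[dimethyl(phenyl)silyl]-3-(methoxymethoxy)hexa-1,5-dien-4-ol | C[Si](C)(c1ccccc1)/C=C(/CO[Si](C)(C)C(C)(C)C)[C@H](O)[C@@H](OCOC)C=C
F6 | step 9 | O9 2-[(pinacolatoboryl)methyl]acrylate of 10 | I/C=C(/CO[Si](C)(C)C(C)(C)C)[C@H](OC(=O)C(=C)CB1OC(C)(C)C(C)(C)O1)[C@@H](OCOC)C=C
F7 | step 9 | 3-[(pinacolatoboryl)methyl] analogue of 13 | I/C=C(/CO[Si](C)(C)C(C)(C)C)[C@@H]1OC(=O)C(CB2OC(C)(C)C(C)(C)O2)=C[C@@H]1OCOC
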